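**Plan**
1. The side chain is cut at C1'=C2' (vinylogous aldol condensation of a C3 methyl group with a C2'–C7' enal). The pyran is then cut at O2–C1 and O2–C3 (cyclodehydration of a C1 acetal onto a C3 methyl ketone that comes from an allyl group).
2. Ring A is contracted at C5. C5 is sp2, carries chlorine and lies between the C6 carbonyl and C4a, which is the C(=O)–C(Cl)=C array left when a dichlorocarbene carbon is inserted into the C=C bond of a cyclic silyl enol ether. C4a–C5 and C5–C6 are therefore cut back to a cyclopentanone trimethylsilyl enol ether (C6=C4a).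
3. The cyclopentanone is cut at C8a–C1 (conjugate addition of a formyl anion equivalent) and C4a–C4 (enolate allylation), leading back to 2-methylcyclopent-2-en-1-one.
4. Forward order: five-membered carbocycle, enlargement to ring A (step 10), pyran ring (step 12), side chain joined last (step 18).
5. Stereochemistry: C8 from Corey–Bakshi–Shibata reduction, C7 from OsO4 dihydroxylation anti to the C8 silyl ether, C5' from Evans alkylation. Both side-chain alkenes become E by Wittig olefination and by elimination.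

Key step: step 10

Remark on numbering: isochromene numbering of the target (O2, C1, C3, C4, C4a, C5 to C8, C8a; side chain C1' to C7') is used for all intermediates. TBS = tert-butyldimethylsilyl.
Remark on transient centres: the configurations written at C4a and C8a in 11 to 17 are the expected ones (each new group anti to its neighbour). Both carbons are sp2 after step 12, so they do not affect the target.

Step 1
Reactants: 1 2-methylcyclopent-2-en-1-one
Product: 2 (R)-2-methylcyclopent-2-en-1-ol
Conditions: (S)-1-methyl-3,3-diphenyltetrahydro-1H,3H-pyrrolo[1,2-c][1,3,2]oxazaborole (10 mol %), BH3·SMe2, THF, −20 °C; MeOH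
Reagents that add atoms: none
Why: Corey–Bakshi–Shibata reduction, in which the ketone binds the oxazaborolidine boron with its larger alkenyl flank away from the catalyst, so that hydride from the coordinated borane should enter on one carbonyl face only (1,2-reduction) and set C8 as R.

Step 2
Reactants: 2 (R)-2-methylcyclopent-2-en-1-ol
Product: 3 (R)-tert-butyldimethyl[(2-methylcyclopent-2-en-1-yl)oxy]silane
Conditions: TBSCl, imidazole, DMF, 23 °C
Reagents that add atoms: tert-butyldimethylsilyl chloride, CC(C)(C)[Si](C)(C)Cl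
Why: Imidazole-promoted silylation of a secondary allylic alcohol, which installs the group that directs the next step and protects C8–OH to the end.

Step 3
Reactants: 3 (R)-tert-butyldimethyl[(2-methylcyclopent-2-en-1-yl)oxy]silane
Product: 4 (1R,2R,5R)-5-(TBSO)-1-methylcyclopentane-1,2-diol
Conditions: OsO4 (2 mol %), NMO, acetone/H2O, 23 °C
Reagents that add atoms: osmium tetroxide, O=[Os](=O)(=O)=O (catalytic carrier of both oxygen atoms); N-methylmorpholine N-oxide, C[N+]1([O-])CCOCC1; water, O
Why: Catalytic OsO4/NMO syn-dihydroxylation, in which the reagent should approach the ring face opposite the allylic silyloxy group, so that the new tertiary C7 hydroxyl lies trans to the C8 oxygen as the target requires (the C6 carbinol centre formed alongside is oxidised away in step 4).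

Step 4
Reactants: 4 (1R,2R,5R)-5-(TBSO)-1-methylcyclopentane-1,2-diol
Product: 5 (2S,3R)-3-(TBSO)-2-hydroxy-2-methylcyclopentan-1-one
Conditions: IBX (2-iodoxybenzoic acid), EtOAc, 75 °C
Reagents that add atoms: none
Why: IBX oxidation of the secondary alcohol; the tertiary C7 hydroxyl cannot be oxidised and IBX converts 1,2-diols into α-ketols without glycol cleavage.

Step 5
Reactants: 5 (2S,3R)-3-(TBSO)-2-hydroxy-2-methylcyclopentan-1-one
Product: 6 (4R,5S)-1,4,5-tris(TBSO)-5-methylcyclopent-1-ene
Conditions: TBSOTf (2.5 equiv), Et3N, CH2Cl2, 0 to 23 °C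
Reagents that add atoms: tert-butyldimethylsilyl trifluoromethanesulfonate, CC(C)(C)[Si](C)(C)OS(=O)(=O)C(F)(F)F
Why: Silyl triflate/amine silylation, which caps the tertiary alcohol and converts the ketone by soft enolisation into its silyl enol ether; this can only form toward C4a because C7 is quaternary.

Step 6
Reactants: 6 (4R,5S)-1,4,5-tris(TBSO)-5-methylcyclopent-1-ene
Product: 7 (4R,5S)-4,5-bis(TBSO)-5-methylcyclopent-2-en-1-one
Conditions: Pd(OAc)2 (1.1 equiv), MeCN, 40 °C
Reagents that add atoms: none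
Why: Saegusa–Ito oxidation, in which palladation of the silyl enol ether at C4a and β-hydride elimination from C8a should give the enone with no regioisomer possible.

Step 7
Reactants: 7 (4R,5S)-4,5-bis(TBSO)-5-methylcyclopent-2-en-1-one, 8 1,3-dithiane, 9 allyl bromide
Product: 12 (2S,3R,4S,5S)-5-allyl-2,3-bis(TBSO)-4-(1,3-dithian-2-yl)-2-methylcyclopentan-1-one, via 2-lithio-1,3-dithiane 10 (not isolated), via lithium enolate 11 (not isolated)
Conditions: 8, n-BuLi, THF, −30 °C; HMPA (2 equiv), −78 °C; 7; then 9, −78 to −30 °C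
Reagents that add atoms: none
Why: Three-component coupling by conjugate addition and enolate alkylation: in THF/HMPA the solvent-separated dithianyllithium should add 1,4 (the carbonyl is shielded by quaternary C7) anti to the C8 silyloxy group, and the regiodefined enolate 11 is C-allylated at C4a anti to the new C8a substituent.

Step 8
Reactants: 12 (2S,3R,4S,5S)-5-allyl-2,3-bis(TBSO)-4-(1,3-dithian-2-yl)-2-methylcyclopentan-1-one
Product: 13 (2S,3R,4S,5S)-5-allyl-2,3-bis(TBSO)-4-(dimethoxymethyl)-2-methylcyclopentan-1-one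
Conditions: PhI(OCOCF3)2 (1.5 equiv), MeOH, 0 °C
Reagents that add atoms: methanol, CO
Why: Oxidative dithioacetal-to-acetal interchange, in which the hypervalent iodine reagent activates sulfur and methanol captures the thionium ion twice; this removes sulfur before the carbene and palladium steps and leaves alkene, ketone and silyl ethers untouched.

Step 9
Reactants: 13 (2S,3R,4S,5S)-5-allyl-2,3-bis(TBSO)-4-(dimethoxymethyl)-2-methylcyclopentan-1-one
Product: 14 {[(3S,4R,5S)-2-allyl-4,5-bis(TBSO)-3-(dimethoxymethyl)-5-methylcyclopent-1-en-1-yl]oxy}trimethylsilane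
Conditions: LiN(iPr)2, THF, −78 °C; Me3SiCl, Et3N, −78 to 0 °C
Reagents that add atoms: chlorotrimethylsilane, C[Si](C)(C)Cl
Why: Enolate O-silylation; C4a carries the only α-hydrogen of the ketone, so deprotonation and trapping can only give the tetrasubstituted C6=C4a trimethylsilyl enol ether.

Step 10
Reactants: 14 {[(3S,4R,5S)-2-allyl-4,5-bis(TBSO)-3-(dimethoxymethyl)-5-methylcyclopent-1-en-1-yl]oxy}trimethylsilane
Product: 16 (4S,5R,6S)-3-allyl-5,6-bis(TBSO)-2-chloro-4-(dimethoxymethyl)-6-methylcyclohex-2-en-1-one, via dichlorocyclopropane 15 (not isolated)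
Conditions: Cl3CCO2Na (4 equiv), DME/tetrachloroethylene, 85 to 100 °C
Reagents that add atoms: sodium trichloroacetate, [Na+].[O-]C(=O)C(Cl)(Cl)Cl (source of C5 and its chlorine as dichlorocarbene, Cl[C]Cl)
Why: Thermal decarboxylation of the trichloroacetate releases dichlorocarbene, which adds in a concerted cheletropic [2+1] fashion to the C6=C4a silyl enol ether and gives the 6,6-dichloro-1-silyloxybicyclo[3.1.0]hexane 15. Departure of the endo chloride is coupled with disrotatory two-electron electrocyclic opening of the cyclopropane across the shared C4a–C6 bond, assisted by lone-pair donation from the silyl ether oxygen, and loss of Me3SiCl from the resulting chloro-substituted oxyallyl cation should leave the 2-chlorocyclohex-2-enone with C4a–C5 and C5–C6 newly formed. The closest known reaction type is the dihalocarbene ring expansion of cyclic trimethylsilyl enol ethers to 2-halocycloalk-2-enones, which also covers tetrasubstituted enol ethers of 2-substituted cyclopentanones. The three-membered ring closes by cycloaddition, whereas ring A arises by one-carbon enlargement of the five-membered ring and not by a cyclisation; no stereocentre of 16 is created, C7, C8 and C8a are spectators, and the face of cyclopropanation is irrelevant because C4a and C5 end up sp2. The step needs chemoselectivity for the enol ether over the allyl alkene and over C–H insertion at the acetal, which the much greater nucleophilicity of the silyl enol ether toward the electrophilic carbene should provide, and the neutral anhydrous carbene source spares the enol ether, the acetal and the silyl ethers.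

Step 11
Reactants: 16 (4S,5R,6S)-3-allyl-5,6-bis(TBSO)-2-chloro-4-(dimethoxymethyl)-6-methylcyclohex-2-en-1-one
Product: 17 (4S,5R,6S)-5,6-bis(TBSO)-2-chloro-4-(dimethoxymethyl)-6-methyl-3-(2-oxopropyl)cyclohex-2-en-1-one
Conditions: PdCl2 (10 mol %), CuCl, O2 (1 atm), DMF/H2O 7:1, 23 °C
Reagents that add atoms: water, O
Why: Tsuji–Wacker oxidation, in which divalent palladium activates the terminal alkene for Markovnikov attack of water and CuCl/O2 reoxidises the zerovalent palladium, giving the methyl ketone (C3=O, C1' methyl) while the tetrasubstituted, electron-poor chloroenone alkene should not react.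

Step 12
Reactants: 17 (4S,5R,6S)-5,6-bis(TBSO)-2-chloro-4-(dimethoxymethyl)-6-methyl-3-(2-oxopropyl)cyclohex-2-en-1-one
Product: 18 (7S,8R)-7,8-bis(TBSO)-5-chloro-3,7-dimethyl-7,8-dihydro-6H-isochromen-6-one
Conditions: camphorsulfonic acid (20 mol %), toluene, 5 Å molecular sieves, 60 °C
Reagents that add atoms: none
Why: Acid-catalysed cyclodehydration of a masked 1,5-dicarbonyl compound (the vinylogous counterpart of the 1,3,5-triketone to 4-pyranone closure), in which the conjugated enol of the C3 ketone attacks the C1 oxocarbenium ion through oxygen and loss of the second methanol across C1–C8a gives the conjugated 4-alkylidene-4H-pyran and erases the C8a centre.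

Step 13
Reactants: 19 bromoacetyl bromide, 20 2-(trimethylsilyl)ethanol
Product: 21 2-(trimethylsilyl)ethyl 2-bromoacetate
Conditions: pyridine, CH2Cl2, 0 °C
Reagents that add atoms: none
Why: Esterification of an alcohol with an acyl bromide, the acyl bromide reacting far faster than the alkyl bromide.

Step 14
Reactants: 22 (R)-4-benzyl-3-propanoyl-1,3-oxazolidin-2-one, 21 2-(trimethylsilyl)ethyl 2-bromoacetate
Product: 24 2-(trimethylsilyl)ethyl (3S)-4-[(4R)-4-benzyl-2-oxo-1,3-oxazolidin-3-yl]-3-methyl-4-oxobutanoate, via sodium Z-enolate 23 (not isolated)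
Conditions: NaN(SiMe3)2, THF, −78 °C; then 21, −78 to −40 °C
Reagents that add atoms: none
Why: Evans asymmetric alkylation, in which the chelated sodium Z-enolate is alkylated by the bromoacetate on the face opposite the benzyl group of the (R)-auxiliary and the future C5' centre is set as S.

Step 15
Reactants: 24 2-(trimethylsilyl)ethyl (3S)-4-[(4R)-4-benzyl-2-oxo-1,3-oxazolidin-3-yl]-3-methyl-4-oxobutanoate
Product: 25 2-(trimethylsilyl)ethyl (3S)-4-(ethylsulfanyl)-3-methyl-4-oxobutanoate
Conditions: EtSH, n-BuLi (gives LiSEt), THF, 0 °C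
Reagents that add atoms: ethanethiol, CCS
Why: Thiolate cleavage of the N-acyloxazolidinone at its exocyclic carbonyl, which is far more electrophilic than the silylethyl ester, so the thioester should form without touching the α-stereocentre.

Step 16
Reactants: 25 2-(trimethylsilyl)ethyl (3S)-4-(ethylsulfanyl)-3-methyl-4-oxobutanoate
Product: 26 2-(trimethylsilyl)ethyl (3S)-3-methyl-4-oxobutanoate
Conditions: Et3SiH, Pd on carbon (10 wt % Pd), acetone, 23 °C
Reagents that add atoms: none
Why: Fukuyama reduction, a palladium-catalysed hydrosilane reduction of the thioester that stops at the aldehyde and is mild enough to preserve the α-stereocentre and the ester.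

Step 17
Reactants: 26 2-(trimethylsilyl)ethyl (3S)-3-methyl-4-oxobutanoate, 27 2-(triphenyl-λ5-phosphanylidene)propanal
Product: 28 2-(trimethylsilyl)ethyl (3S,4E)-3,5-dimethyl-6-oxohex-4-enoate
Conditions: toluene, 90 °C
Reagents that add atoms: none
Why: Wittig olefination with a stabilised formyl ylide, which should give the E trisubstituted enal and needs no base that could epimerise the α-branched aldehyde.

Step 18
Reactants: 18 (7S,8R)-7,8-bis(TBSO)-5-chloro-3,7-dimethyl-7,8-dihydro-6H-isochromen-6-one, 28 2-(trimethylsilyl)ethyl (3S,4E)-3,5-dimethyl-6-oxohex-4-enoate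
Product: 32 2-(trimethylsilyl)ethyl (3S,4E,6E)-7-[(7S,8R)-7,8-bis(TBSO)-5-chloro-7-methyl-6-oxo-7,8-dihydro-6H-isochromen-3-yl]-3,5-dimethylhepta-4,6-dienoate, via lithium trienolate 29 (not isolated), via lithium aldolate 30 (not isolated), via allylic mesylate 31 (not isolated)
Conditions: LiN(SiMe3)2, THF, −78 °C; 28; MsCl, −78 to 0 °C; DBU, 0 to 23 °C
Reagents that add atoms: none
Why: Vinylogous aldol condensation: the C3 methyl group is the terminus of a doubly vinylogous ketone (as in 2-methyl-4-pyranones), so the amide base should give trienolate 29, which adds through C1' to the enal carbonyl at −78 °C, and mesylation followed by E1cB elimination gives the conjugated E C1'=C2' alkene, while the low temperature and the preformed enolate protect the C5' centre.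

Step 19
Reactants: 32 2-(trimethylsilyl)ethyl (3S,4E,6E)-7-[(7S,8R)-7,8-bis(TBSO)-5-chloro-7-methyl-6-oxo-7,8-dihydro-6H-isochromen-3-yl]-3,5-dimethylhepta-4,6-dienoate
Product: 33 (3S,4E,6E)-7-[(7S,8R)-5-chloro-7,8-dihydroxy-7-methyl-6-oxo-7,8-dihydro-6H-isochromen-3-yl]-3,5-dimethylhepta-4,6-dienoic acid (CNP0532378.1)
Conditions: tris(dimethylamino)sulfonium difluorotrimethylsilicate (TASF), DMF, 0 to 23 °C; then aq. NH4Cl/dilute HCl to pH 4
Reagents that add atoms: none
Why: Fluoride-mediated global deprotection, in which anhydrous fluoride cleaves both silyl ethers and fragments the 2-(trimethylsilyl)ethyl ester to fluorosilane, ethene and carboxylate in one operation under conditions the chlorinated pyranoquinone core and its α-ketol should tolerate.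

**Compound list**
1 | 2-methylcyclopent-2-en-1-one | CC1=CCCC1=O | starting material
2 | (R)-2-methylcyclopent-2-en-1-ol | CC1=CCC[C@H]1O | intermediate
3 | (R)-tert-butyldimethyl[(2-methylcyclopent-2-en-1-yl)oxy]silane | CC1=CCC[C@H]1O[Si](C)(C)C(C)(C)C | intermediate
4 | (1R,2R,5R)-5-(TBSO)-1-methylcyclopentane-1,2-diol | O[C@H]1[C@@](C)(O)[C@H](O[Si](C)(C)C(C)(C)C)CC1 | intermediate
5 | (2S,3R)-3-(TBSO)-2-hydroxy-2-methylcyclopentan-1-one | O=C1[C@@](C)(O)[C@H](O[Si](C)(C)C(C)(C)C)CC1 | intermediate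
6 | (4R,5S)-1,4,5-tris(TBSO)-5-methylcyclopent-1-ene | C[C@]1(O[Si](C)(C)C(C)(C)C)[C@H](O[Si](C)(C)C(C)(C)C)CC=C1O[Si](C)(C)C(C)(C)C | intermediate
7 | (4R,5S)-4,5-bis(TBSO)-5-methylcyclopent-2-en-1-one | O=C1[C@@](C)(O[Si](C)(C)C(C)(C)C)[C@H](O[Si](C)(C)C(C)(C)C)C=C1 | intermediate
8 | 1,3-dithiane | C1CSCSC1 | starting material
9 | allyl bromide | C=CCBr | starting material
10 | 2-lithio-1,3-dithiane | [Li]C1SCCCS1 | intermediate (not isolated)
11 | lithium (4R,5S)-4,5-bis(TBSO)-3-(1,3-dithian-2-yl)-5-methylcyclopent-1-en-1-olate, dithianyl trans to the C4 silyloxy group | C[C@]1(O[Si](C)(C)C(C)(C)C)[C@H](O[Si](C)(C)C(C)(C)C)[C@@H](C2SCCCS2)C=C1[O-].[Li+] | intermediate (not isolated)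
12 | (2S,3R,4S,5S)-5-allyl-2,3-bis(TBSO)-4-(1,3-dithian-2-yl)-2-methylcyclopentan-1-one | O=C1[C@@](C)(O[Si](C)(C)C(C)(C)C)[C@H](O[Si](C)(C)C(C)(C)C)[C@@H](C2SCCCS2)[C@@H]1CC=C | intermediate
13 | (2S,3R,4S,5S)-5-allyl-2,3-bis(TBSO)-4-(dimethoxymethyl)-2-methylcyclopentan-1-one | O=C1[C@@](C)(O[Si](C)(C)C(C)(C)C)[C@H](O[Si](C)(C)C(C)(C)C)[C@@H](C(OC)OC)[C@@H]1CC=C | intermediate
14 | {[(3S,4R,5S)-2-allyl-4,5-bis(TBSO)-3-(dimethoxymethyl)-5-methylcyclopent-1-en-1-yl]oxy}trimethylsilane | C=CCC1=C(O[Si](C)(C)C)[C@@](C)(O[Si](C)(C)C(C)(C)C)[C@H](O[Si](C)(C)C(C)(C)C)[C@H]1C(OC)OC | intermediate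
15 | 5-allyl-2,3-bis(TBSO)-6,6-dichloro-4-(dimethoxymethyl)-2-methyl-1-(trimethylsilyloxy)bicyclo[3.1.0]hexane (C7, C8, C8a as in 14; cyclopropane face not defined) | C=CCC12C(Cl)(Cl)C1(O[Si](C)(C)C)[C@@](C)(O[Si](C)(C)C(C)(C)C)[C@H](O[Si](C)(C)C(C)(C)C)[C@H]2C(OC)OC | intermediate (not isolated)
16 | (4S,5R,6S)-3-allyl-5,6-bis(TBSO)-2-chloro-4-(dimethoxymethyl)-6-methylcyclohex-2-en-1-one | C=CCC1=C(Cl)C(=O)[C@@](C)(O[Si](C)(C)C(C)(C)C)[C@H](O[Si](C)(C)C(C)(C)C)[C@H]1C(OC)OC | intermediate
17 | (4S,5R,6S)-5,6-bis(TBSO)-2-chloro-4-(dimethoxymethyl)-6-methyl-3-(2-oxopropyl)cyclohex-2-en-1-one | CC(=O)CC1=C(Cl)C(=O)[C@@](C)(O[Si](C)(C)C(C)(C)C)[C@H](O[Si](C)(C)C(C)(C)C)[C@H]1C(OC)OC | intermediate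
18 | (7S,8R)-7,8-bis(TBSO)-5-chloro-3,7-dimethyl-7,8-dihydro-6H-isochromen-6-one | CC1=CC2=C(Cl)C(=O)[C@@](C)(O[Si](C)(C)C(C)(C)C)[C@H](O[Si](C)(C)C(C)(C)C)C2=CO1 | intermediate
19 | bromoacetyl bromide | BrCC(Br)=O | starting material
20 | 2-(trimethylsilyl)ethanol | C[Si](C)(C)CCO | starting material
21 | 2-(trimethylsilyl)ethyl 2-bromoacetate | C[Si](C)(C)CCOC(=O)CBr | intermediate
22 | (R)-4-benzyl-3-propanoyl-1,3-oxazolidin-2-one | CCC(=O)N1[C@H](Cc2ccccc2)COC1=O | starting material
23 | sodium (Z)-enolate of 22 | C/C=C(\[O-])N1[C@H](Cc2ccccc2)COC1=O.[Na+] | intermediate (not isolated)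
24 | 2-(trimethylsilyl)ethyl (3S)-4-[(4R)-4-benzyl-2-oxo-1,3-oxazolidin-3-yl]-3-methyl-4-oxobutanoate | O=C([C@@H](C)CC(=O)OCC[Si](C)(C)C)N1[C@H](Cc2ccccc2)COC1=O | intermediate
25 | 2-(trimethylsilyl)ethyl (3S)-4-(ethylsulfanyl)-3-methyl-4-oxobutanoate | CCSC(=O)[C@@H](C)CC(=O)OCC[Si](C)(C)C | intermediate
26 | 2-(trimethylsilyl)ethyl (3S)-3-methyl-4-oxobutanoate | O=C[C@@H](C)CC(=O)OCC[Si](C)(C)C | intermediate
27 | 2-(triphenyl-λ5-phosphanylidene)propanal | CC(C=O)=P(c1ccccc1)(c1ccccc1)c1ccccc1 | starting material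
28 | 2-(trimethylsilyl)ethyl (3S,4E)-3,5-dimethyl-6-oxohex-4-enoate | O=C/C(C)=C/[C@@H](C)CC(=O)OCC[Si](C)(C)C | intermediate
29 | lithium (7S,8R)-7,8-bis(TBSO)-5-chloro-7-methyl-3-methylidene-7,8-dihydro-3H-isochromen-6-olate | C=C1C=C2C(Cl)=C([O-])[C@@](C)(O[Si](C)(C)C(C)(C)C)[C@H](O[Si](C)(C)C(C)(C)C)C2=CO1.[Li+] | intermediate (not isolated)
30 | lithium (3S,4E)-7-[(7S,8R)-7,8-bis(TBSO)-5-chloro-7-methyl-6-oxo-7,8-dihydro-6H-isochromen-3-yl]-3,5-dimethyl-1-oxo-1-[2-(trimethylsilyl)ethoxy]hept-4-en-6-olate (C2' epimers) | CC(/C([O-])CC1=CC2=C(Cl)C(=O)[C@@](C)(O[Si](C)(C)C(C)(C)C)[C@H](O[Si](C)(C)C(C)(C)C)C2=CO1)=C\[C@@H](C)CC(=O)OCC[Si](C)(C)C.[Li+] | intermediate (not isolated)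
31 | 2-(trimethylsilyl)ethyl (3S,4E)-7-[(7S,8R)-7,8-bis(TBSO)-5-chloro-7-methyl-6-oxo-7,8-dihydro-6H-isochromen-3-yl]-6-(methanesulfonyloxy)-3,5-dimethylhept-4-enoate (C2' epimers) | CC(/C(OS(C)(=O)=O)CC1=CC2=C(Cl)C(=O)[C@@](C)(O[Si](C)(C)C(C)(C)C)[C@H](O[Si](C)(C)C(C)(C)C)C2=CO1)=C\[C@@H](C)CC(=O)OCC[Si](C)(C)C | intermediate (not isolated)
32 | 2-(trimethylsilyl)ethyl (3S,4E,6E)-7-[(7S,8R)-7,8-bis(TBSO)-5-chloro-7-methyl-6-oxo-7,8-dihydro-6H-isochromen-3-yl]-3,5-dimethylhepta-4,6-dienoate | CC(/C=C/C1=CC2=C(Cl)C(=O)[C@@](C)(O[Si](C)(C)C(C)(C)C)[C@H](O[Si](C)(C)C(C)(C)C)C2=CO1)=C\[C@@H](C)CC(=O)OCC[Si](C)(C)C | intermediate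
33 | (3S,4E,6E)-7-[(7S,8R)-5-chloro-7,8-dihydroxy-7-methyl-6-oxo-7,8-dihydro-6H-isochromen-3-yl]-3,5-dimethylhepta-4,6-dienoic acid | CC(/C=C/C1=CC2=C(Cl)C(=O)[C@@](C)(O)[C@H](O)C2=CO1)=C\[C@@H](C)CC(=O)O | target

**Step count and risks**
Total step count: 19 (steps 1 to 12 core, steps 13 to 17 side chain, steps 18 and 19 endgame).
Longest linear sequence: 14 steps (1 to 12, 18, 19) from 2-methylcyclopent-2-en-1-one.

Steps most likely to fail:

Step 10 (key step). Carbene addition to the hindered tetrasubstituted enol ether may be slow, so that loss of the silyl enol ether, cyclopropanation of the allyl group or incomplete opening of the adduct compete. The fallback sets out from 14 and replaces the halocarbene by a methylene transfer with later chlorination. Simmons–Smith cyclopropanation (Et2Zn, CH2I2, CH2Cl2, 0 °C, one equivalent so that the enol ether reacts before the allyl group) would give the silyloxycyclopropane F1. Oxidative ring opening with FeCl3 in DMF (Ito–Saegusa ring expansion) would give the ring-enlarged β-chloro ketone F2, and NaOAc in MeOH would give the chlorine-free cyclohexenone F3. Wacker oxidation and acid cyclodehydration as in steps 11 and 12 would give the methyl ketone F4 and the bicyclic pyranone F5. Electrophilic chlorination of F5 with N-chlorosuccinimide (MeCN, 0 °C) at C5, the nucleophilic α-carbon of the doubly vinylogous ester, comes back to the route at 18.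

Step 18. Proton transfer from the γ-position (C5') of the enal to the trienolate would cost material and configuration, the trienolate may react through C4 instead of C1', and the aldolate may revert before elimination. The fallback sets out from 18 and uses Lewis-acid instead of base activation. TBSOTf/Et3N (CH2Cl2, −78 °C) would give the silyl trienol ether F6. A BF3·OEt2-promoted vinylogous Mukaiyama aldol addition to 28 at −78 °C would give the β-hydroxy adduct F7. MsCl/Et3N followed by DBU would pass through mesylate 31 and come back to the route at 32.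

Step 7. The basic organolithium may add 1,2 or remove the γ-hydrogen at C8 (loss of the C8 configuration), and the enolate allylation may stop short or go twice. The fallback sets out from 7 and uses a radical instead of an anionic formyl equivalent. Benzophenone-sensitised photochemical addition of 1,3-dioxolane (as solvent, 350 nm) would give the dioxolanyl ketone F8, anti to the C8 silyloxy group. Deprotonation at C4a with LiN(iPr)2 and alkylation with allyl bromide (THF, −78 to 0 °C) would give the allylated ketone F9. Acetal exchange (MeOH, HC(OMe)3, pyridinium p-toluenesulfonate, 23 °C) comes back to the route at 13.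

**Further compounds**
F1 | step 10 | 5-allyl-2,3-bis(TBSO)-4-(dimethoxymethyl)-2-methyl-1-(trimethylsilyloxy)bicyclo[3.1.0]hexane (C7, C8, C8a as in 14) | C=CCC12CC1(O[Si](C)(C)C)[C@@](C)(O[Si](C)(C)C(C)(C)C)[C@H](O[Si](C)(C)C(C)(C)C)[C@H]2C(OC)OC
F2 | step 10 | (4S,5R,6S)-3-allyl-5,6-bis(TBSO)-3-chloro-4-(dimethoxymethyl)-6-methylcyclohexan-1-one (C3 epimers) | C=CCC1(Cl)CC(=O)[C@@](C)(O[Si](C)(C)C(C)(C)C)[C@H](O[Si](C)(C)C(C)(C)C)[C@H]1C(OC)OC
F3 | step 10 | (4S,5R,6S)-3-allyl-5,6-bis(TBSO)-4-(dimethoxymethyl)-6-methylcyclohex-2-en-1-one | C=CCC1=CC(=O)[C@@](C)(O[Si](C)(C)C(C)(C)C)[C@H](O[Si](C)(C)C(C)(C)C)[C@H]1C(OC)OC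
F4 | step 10 | (4S,5R,6S)-5,6-bis(TBSO)-4-(dimethoxymethyl)-6-methyl-3-(2-oxopropyl)cyclohex-2-en-1-one | CC(=O)CC1=CC(=O)[C@@](C)(O[Si](C)(C)C(C)(C)C)[C@H](O[Si](C)(C)C(C)(C)C)[C@H]1C(OC)OC
F5 | step 10 | (7S,8R)-7,8-bis(TBSO)-3,7-dimethyl-7,8-dihydro-6H-isochromen-6-one | CC1=CC2=CC(=O)[C@@](C)(O[Si](C)(C)C(C)(C)C)[C@H](O[Si](C)(C)C(C)(C)C)C2=CO1
F6 | step 18 | tert-butyl{[(7S,8R)-7,8-bis(TBSO)-5-chloro-7-methyl-3-methylidene-7,8-dihydro-3H-isochromen-6-yl]oxy}dimethylsilane | C=C1C=C2C(Cl)=C(O[Si](C)(C)C(C)(C)C)[C@@](C)(O[Si](C)(C)C(C)(C)C)[C@H](O[Si](C)(C)C(C)(C)C)C2=CO1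
F7 | step 18 | 2-(trimethylsilyl)ethyl (3S,4E)-7-[(7S,8R)-7,8-bis(TBSO)-5-chloro-7-methyl-6-oxo-7,8-dihydro-6H-isochromen-3-yl]-6-hydroxy-3,5-dimethylhept-4-enoate (C2' epimers) | CC(/C(O)CC1=CC2=C(Cl)C(=O)[C@@](C)(O[Si](C)(C)C(C)(C)C)[C@H](O[Si](C)(C)C(C)(C)C)C2=CO1)=C\[C@@H](C)CC(=O)OCC[Si](C)(C)C
F8 | step 7 | (2S,3R,4S)-2,3-bis(TBSO)-4-(1,3-dioxolan-2-yl)-2-methylcyclopentan-1-one | O=C1[C@@](C)(O[Si](C)(C)C(C)(C)C)[C@H](O[Si](C)(C)C(C)(C)C)[C@@H](C2OCCO2)C1
F9 | step 7 | (2S,3R,4S,5S)-5-allyl-2,3-bis(TBSO)-4-(1,3-dioxolan-2-yl)-2-methylcyclopentan-1-one | O=C1[C@@](C)(O[Si](C)(C)C(C)(C)C)[C@H](O[Si](C)(C)C(C)(C)C)[C@@H](C2OCCO2)[C@@H]1CC=C
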